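**Retrosynthetic overview**

- Ring C is the only ring that has to be made. It is opened last, at both of its bonds to ring A (aryl ether O1–C8a and aryl ketone C4–C4a), which gives 3,4,5-trimethoxybenzyne and an (S)-3-aryl-3-oxypropanoyl donor; one aryne addition/acyl-transfer annulation joins them again.
- Enabling feature: O1 and C4 sit on neighbouring carbons (C8a, C4a) of ring A and are 1,3-related through C2–C3, so a β-alkoxide can add to an aryne and the aryl anion can close ring C through a six-membered transition state. The C5 methoxy group next to C4a polarises the aryne so that oxygen goes to C8a and the acyl carbon to C4a.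
- Chain fragment: commercial β-keto ester, asymmetric transfer hydrogenation (sets C2), Weinreb amide, trimethylsilyl ether as latent alkoxide. The silyl group and the amine auxiliary both leave in the key step.
- Aryne precursor: 3,4,5-trimethoxyphenol, ortho-bromination, then silylation/retro-Brook/triflation in one flask.
- Order of ring formation: rings A and B are bought; ring C is formed in the final step.

Key step: step 6

Assumption: flavanone numbering is used (O1, C2, C3, C4, C4a, C5 to C8, C8a; ring A = trimethoxybenzo ring, ring B = 3,4-dimethoxyphenyl ring, ring C = pyranone ring), and 3,4,5-trimethoxyphenol and ethyl 3-(3,4-dimethoxyphenyl)-3-oxopropanoate are taken as purchasable.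

**Route**

Step 1
Reactants: 1 3,4,5-trimethoxyphenol
Product: 2 2-bromo-3,4,5-trimethoxyphenol
Conditions: NBS (1.0 equiv), CH2Cl2, −40 → 0 °C, dark
Reagents that add atoms: N-bromosuccinimide, O=C1CCC(=O)N1Br
Why: Electrophilic aromatic bromination; the two free ring positions are equivalent and both ortho to the hydroxyl group, so one equivalent of NBS at low temperature should give a single monobromide.

Step 2
Reactants: 2 2-bromo-3,4,5-trimethoxyphenol
Product: 5 3,4,5-trimethoxy-2-(trimethylsilyl)phenyl trifluoromethanesulfonate, via aryl silyl ether 3 (not isolated), via lithium silylphenoxide 4 (not isolated)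
Conditions: HMDS, THF, 65 °C, then evaporation; n-BuLi, THF, −78 °C; Tf2O, −78 °C → rt
Reagents that add atoms: hexamethyldisilazane, C[Si](C)(C)N[Si](C)(C)C; trifluoromethanesulfonic anhydride, O=S(=O)(OS(=O)(=O)C(F)(F)F)C(F)(F)F
Why: O-silylation to 3, bromine–lithium exchange followed at once by the anionic 1,3-O-to-C silyl shift (retro-Brook rearrangement) to phenoxide 4, and O-triflation is the standard one-flask route from ortho-bromophenols to ortho-silylaryl triflates.

Step 3
Reactants: 6 ethyl 3-(3,4-dimethoxyphenyl)-3-oxopropanoate
Product: 7 ethyl (3S)-3-(3,4-dimethoxyphenyl)-3-hydroxypropanoate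
Conditions: RuCl(p-cymene)[(S,S)-TsDPEN] (1 mol %), HCO2H/Et3N (5:2), DMF, 40 °C
Reagents that add atoms: none
Why: Noyori asymmetric transfer hydrogenation of an aryl ketone; the (S,S)-TsDPEN ligand on ruthenium controls the face of hydride delivery in the six-membered, CH/π-organised transition state and should set the (S)-carbinol that becomes C2 of the target.

Step 4
Reactants: 7 ethyl (3S)-3-(3,4-dimethoxyphenyl)-3-hydroxypropanoate
Product: 8 (3S)-3-(3,4-dimethoxyphenyl)-3-hydroxy-N-methoxy-N-methylpropanamide
Conditions: MeNH(OMe)·HCl (3 equiv), i-PrMgCl (6 equiv), THF, −20 → 0 °C; aq NH4Cl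
Reagents that add atoms: N,O-dimethylhydroxylamine hydrochloride, CNOC.Cl
Why: Weinreb amide formation by aminolysis of the ester with the chloromagnesium amide of N,O-dimethylhydroxylamine, a standard operation on β-hydroxy esters that does not touch the carbinol center.

Step 5
Reactants: 8 (3S)-3-(3,4-dimethoxyphenyl)-3-hydroxy-N-methoxy-N-methylpropanamide
Product: 9 (3S)-3-(3,4-dimethoxyphenyl)-N-methoxy-N-methyl-3-[(trimethylsilyl)oxy]propanamide
Conditions: TMSCl (1.2 equiv), imidazole (2 equiv), CH2Cl2, 0 °C
Reagents that add atoms: chlorotrimethylsilane, C[Si](C)(C)Cl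
Why: Routine O-silylation of a secondary alcohol; the trimethylsilyl ether serves as the fluoride-labile, proton-free source of the alkoxide for the key step.

Step 6
Reactants: 5 3,4,5-trimethoxy-2-(trimethylsilyl)phenyl trifluoromethanesulfonate (1.5 equiv); 9 (3S)-3-(3,4-dimethoxyphenyl)-N-methoxy-N-methyl-3-[(trimethylsilyl)oxy]propanamide (1.0 equiv)
Product: 14 (2S)-5,6,7,3',4'-pentamethoxyflavanone, via 3,4,5-trimethoxybenzyne 10 (not isolated), via potassium alkoxide 11 (not isolated), via aryl anion 12 (not isolated), via hemiaminal alkoxide 13 (not isolated)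
Conditions: KF (3.5 equiv), 18-crown-6 (3.5 equiv, added slowly), THF, 0 °C → rt; then 1 M aq HCl, 0 °C
Reagents that add atoms: none
Why: Proposed new method: fluoride (freed gradually by the crown ether) strips both silyl groups, so aryne 10 and alkoxide 11 arise together in a medium that holds no proton source; 11 adds to the aryne carbon remote from the flanking methoxy group (the future C8a), the aryl anion 12 so formed carries its charge at C4a, and it attacks the Weinreb carbonyl to give hemiaminal alkoxide 13, which releases the ketone only in the acidic quench. The closest known reaction type is the aryne annulation of salicylate esters to xanthones (phenoxide addition to an aryne, then ring closure of the aryl anion onto the ester), together with the O-arylation of aliphatic alcohols by arynes; new is an aliphatic β-alkoxide that carries an enolisable amide as the internal acyl donor. Ring C closes by 6-exo-trig attack of the C4a carbanion on the amide carbonyl, directly after the intermolecular O1–C8a bond formation. No stereocenter is created: C2 comes from 9 with its C–O bond never broken, and it is protected because no enolisable ketone (hence no retro-oxa-Michael ring opening) exists before the quench; the C4 center of 13 is lost there. The step needs regioselective addition, secured by the C5 methoxy group, whose inductive effect distorts the aryne so that nucleophiles attack the distal carbon, and it needs acyl transfer to outrun protonation or internal proton transfer, secured by the proton-free medium and the six-membered transition state. The amide was chosen because an amide enolate is the poorest leaving group for retro-aldol cleavage of 11 and because its tetrahedral adduct does not collapse to release a strong base in the flask.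

**Compound list**

1 | 3,4,5-trimethoxyphenol | COc1cc(O)cc(OC)c1OC | starting material
2 | 2-bromo-3,4,5-trimethoxyphenol | COc1cc(O)c(Br)c(OC)c1OC | intermediate
3 | (2-bromo-3,4,5-trimethoxyphenoxy)trimethylsilane (not isolated) | COc1cc(O[Si](C)(C)C)c(Br)c(OC)c1OC | intermediate
4 | lithium 3,4,5-trimethoxy-2-(trimethylsilyl)phenolate (not isolated) | COc1cc([O-])c([Si](C)(C)C)c(OC)c1OC.[Li+] | intermediate
5 | 3,4,5-trimethoxy-2-(trimethylsilyl)phenyl trifluoromethanesulfonate | COc1cc(OS(=O)(=O)C(F)(F)F)c([Si](C)(C)C)c(OC)c1OC | intermediate
6 | ethyl 3-(3,4-dimethoxyphenyl)-3-oxopropanoate | CCOC(=O)CC(=O)c1ccc(OC)c(OC)c1 | starting material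
7 | ethyl (3S)-3-(3,4-dimethoxyphenyl)-3-hydroxypropanoate | CCOC(=O)C[C@H](O)c1ccc(OC)c(OC)c1 | intermediate
8 | (3S)-3-(3,4-dimethoxyphenyl)-3-hydroxy-N-methoxy-N-methylpropanamide | CON(C)C(=O)C[C@H](O)c1ccc(OC)c(OC)c1 | intermediate
9 | (3S)-3-(3,4-dimethoxyphenyl)-N-methoxy-N-methyl-3-[(trimethylsilyl)oxy]propanamide | CON(C)C(=O)C[C@H](O[Si](C)(C)C)c1ccc(OC)c(OC)c1 | intermediate
10 | 3,4,5-trimethoxybenzyne (1,2-didehydro-3,4,5-trimethoxybenzene; not isolated) | COC1=C(OC)C(OC)=CC#C1 | intermediate
11 | potassium (1S)-1-(3,4-dimethoxyphenyl)-3-[methoxy(methyl)amino]-3-oxopropan-1-olate (not isolated) | CON(C)C(=O)C[C@H]([O-])c1ccc(OC)c(OC)c1.[K+] | intermediate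
12 | potassium 6-{(1S)-1-(3,4-dimethoxyphenyl)-3-[methoxy(methyl)amino]-3-oxopropoxy}-2,3,4-trimethoxybenzen-1-ide (not isolated) | CON(C)C(=O)C[C@H](Oc1cc(OC)c(OC)c(OC)[c-]1)c1ccc(OC)c(OC)c1.[K+] | intermediate
13 | potassium (2S)-2-(3,4-dimethoxyphenyl)-5,6,7-trimethoxy-4-[methoxy(methyl)amino]-3,4-dihydro-2H-chromen-4-olate (mixture at C4; not isolated) | CON(C)C1([O-])C[C@@H](c2ccc(OC)c(OC)c2)Oc2cc(OC)c(OC)c(OC)c21.[K+] | intermediate
14 | (2S)-2-(3,4-dimethoxyphenyl)-5,6,7-trimethoxy-2,3-dihydro-4H-chromen-4-one, (2S)-5,6,7,3',4'-pentamethoxyflavanone | COc1ccc([C@@H]2CC(=O)c3c(cc(OC)c(OC)c3OC)O2)cc1OC | target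

**Summary**

Total step count: 6.
Longest linear sequence: 4 steps (6 → 7 → 8 → 9 → 14); the aryne precursor branch is 2 steps (1 → 2 → 5).

**Steps most likely to fail, with fallbacks**

1. Step 6 (proposed new method). What may go wrong: quenching of the aryl anion by adventitious protons or by internal proton transfer from C3 before acyl transfer; retro-aldol equilibration of the alkoxide with loss of configuration; or attack of the alkoxide at the sulfonyl sulfur of the triflate instead of at the aryne. The fallback uses known chemistry, sets out from 1 and comes back at 14, building ring C first and setting C2 last. Friedel–Crafts acetylation of 1 ortho to the hydroxyl group (AcOH, BF3·OEt2, 90 °C) would give 1-(6-hydroxy-2,3,4-trimethoxyphenyl)ethan-1-one F1. Condensation with N,N-dimethylformamide dimethyl acetal (toluene, 100 °C) would give (2E)-3-(dimethylamino)-1-(6-hydroxy-2,3,4-trimethoxyphenyl)prop-2-en-1-one F2. Acid-induced cyclisation (HCl, CH2Cl2, rt) would give 5,6,7-trimethoxy-4H-chromen-4-one F3. Enantioselective conjugate addition of (3,4-dimethoxyphenyl)boronic acid under divalent palladium catalysis (Pd(OCOCF3)2, t-BuPyOX ligand, NH4PF6, H2O, 1,2-dichloroethane, 60 °C) would then give 14. The (R)-configured ligand is expected to give the (2S) product, by analogy with the facial sense of the (S)-ligand on cyclic enones; this assignment should be confirmed before use.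

2. Step 1. What may go wrong: over-bromination at the second, equally activated ortho position, or oxidation of the very electron-rich phenol to a quinone by the bromine source. The fallback sets out from 1 and comes back at 2, placing the bromine through a carbanion instead of an electrophilic substitution. Methoxymethyl ether formation (MOMCl, i-Pr2NEt, CH2Cl2, 0 °C) would give 1,2,3-trimethoxy-5-(methoxymethoxy)benzene F4. Directed ortho-lithiation between the two oxygen substituents (n-BuLi, THF, 0 °C) would give [2,3,4-trimethoxy-6-(methoxymethoxy)phenyl]lithium F5. Quenching with 1,2-dibromotetrachloroethane (−78 °C → rt) would give 2-bromo-3,4,5-trimethoxy-1-(methoxymethoxy)benzene F6, and acetal cleavage (HCl, MeOH, 40 °C) would give 2.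

3. Step 4. What may go wrong: retro-aldol cleavage or dehydration of the magnesium β-alkoxide under the strongly basic aminolysis conditions, with loss of material or of enantiomeric purity. The fallback sets out from 7 and comes back at 8, separating ester cleavage from amide formation. Mild saponification (LiOH, THF/H2O, 0 °C, then acidification to pH 3) would give (3S)-3-(3,4-dimethoxyphenyl)-3-hydroxypropanoic acid F7. Carbodiimide coupling with N,O-dimethylhydroxylamine hydrochloride (EDC·HCl, N-methylmorpholine, CH2Cl2, 0 °C) would give 8.

**Further compounds**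

F1 | step 6 | 1-(6-hydroxy-2,3,4-trimethoxyphenyl)ethan-1-one | CC(=O)c1c(O)cc(OC)c(OC)c1OC
F2 | step 6 | (2E)-3-(dimethylamino)-1-(6-hydroxy-2,3,4-trimethoxyphenyl)prop-2-en-1-one | CN(C)/C=C/C(=O)c1c(O)cc(OC)c(OC)c1OC
F3 | step 6 | 5,6,7-trimethoxy-4H-chromen-4-one | COc1cc2occc(=O)c2c(OC)c1OC
F4 | step 1 | 1,2,3-trimethoxy-5-(methoxymethoxy)benzene | COCOc1cc(OC)c(OC)c(OC)c1
F5 | step 1 | [2,3,4-trimethoxy-6-(methoxymethoxy)phenyl]lithium | [Li]c1c(OCOC)cc(OC)c(OC)c1OC
F6 | step 1 | 2-bromo-3,4,5-trimethoxy-1-(methoxymethoxy)benzene | COCOc1cc(OC)c(OC)c(OC)c1Br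
F7 | step 4 | (3S)-3-(3,4-dimethoxyphenyl)-3-hydroxypropanoic acid | OC(=O)C[C@H](O)c1ccc(OC)c(OC)c1
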